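The route rests on building ring C between the two finished halves. Ring C is a pentasubstituted benzene: C7a' carries O1', C4' a hydroxyl, C3a' (between them) carries C3', C7' carries C2 of unit 1, and C5' and C6' are CH. This 1,3-dioxygenation is what a vinylketene (C7a' as carbonyl carbon, then C5', C6', C7') and an ynol ether (C4'–O, C3a') give on benzannulation. One operation joins the fragments, forms four skeletal bonds and leaves the two oxygens differentiated (free on C7a', silylated on C4'). Its precursors are a diazo enone on C2 of the permethylated, chlorinated unit 1 and a triisopropylsiloxyalkyne carrying C3' and C2'.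

Key step: step 16

Remarks on the chemistry
- Locants: unit 1 is the dihydrobenzofuran that carries the styryl group (ring A = aryl on C3, ring B = its benzo ring). Unit 2 has primed locants (ring C = its benzo ring, ring E = aryl on C2', ring F = aryl on C3').
- In step 6, whichever pseudoenantiomer of salt 11 (quinidine- or quinine-derived) delivers the (2S,3S) ester is taken.
- C2' is carried as one defined configuration, but step 17 passes through the C2' cation, so stereochemical leakage at C2' before that step is harmless.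

Step 1
Reactants: 1 1-chloro-3,5-dimethoxybenzene
Product: 3 2-chloro-4,6-dimethoxybenzaldehyde, via iminium salt 2 (not isolated)
Conditions: POCl3, DMF, 0 → 80 °C; then H2O
Reagents that add atoms: N,N-dimethylformamide CN(C)C=O; water O
Why: Vilsmeier–Haack formylation should go para to one methoxy group and ortho to the other, next to chlorine, as it does for the bromo analogue, which places the future C3 carbon between the chloride (future C4) and an oxygen (future O1).

Step 2
Reactants: 3 2-chloro-4,6-dimethoxybenzaldehyde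
Product: 4 2-chloro-6-hydroxy-4-methoxybenzaldehyde
Conditions: BCl3, CH2Cl2, −78 → 0 °C; H2O
Reagents that add atoms: none
Why: Chelation-controlled ether cleavage: BCl3 bound to the aldehyde oxygen should remove only the ortho methyl group through a six-membered chelate and leave the para methoxy group (future C6–OMe) intact.

Step 3
Reactants: 4 2-chloro-6-hydroxy-4-methoxybenzaldehyde; 5 1-bromo-3,5-dimethoxybenzene
Product: 7 racemic 3-chloro-2-[(3,5-dimethoxyphenyl)(hydroxy)methyl]-5-methoxyphenol, via Grignard reagent 6 (not isolated)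
Conditions: 5, Mg, THF, reflux; then 4 (0.4 equiv relative to 6), THF, 0 °C → rt; aq NH4Cl
Reagents that add atoms: none
Why: Grignard addition to the aldehyde, the first equivalent of 6 being spent on the phenol, should give the diaryl carbinol, whose stereocentre is of no consequence because it becomes planar in step 6.

Step 4
Reactants: 7 racemic 3-chloro-2-[(3,5-dimethoxyphenyl)(hydroxy)methyl]-5-methoxyphenol
Product: 8 racemic 3-chloro-2-[(3,5-dimethoxyphenyl)(4-methylbenzenesulfonyl)methyl]-5-methoxyphenol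
Conditions: p-TolSO2Na, p-TsOH·H2O, CH2Cl2, rt
Reagents that add atoms: sodium 4-methylbenzenesulfinate Cc1ccc(cc1)S(=O)[O-].[Na+]
Why: Acid ionises the carbinol, whose cation is stabilised by the ortho hydroxyl and para methoxy groups, and the sulfinate captures it at sulfur (SN1 sulfone formation) to give a bench-stable precursor of the o-quinone methide.

Step 5
Reactants: 9 quinidine or quinine; 10 tert-butyl bromoacetate
Product: 11 N-(2-tert-butoxy-2-oxoethyl)quinidinium or -quininium bromide (alkylated at the quinuclidine nitrogen)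
Conditions: THF, rt
Reagents that add atoms: none
Why: Menshutkin alkylation should occur at the quinuclidine nitrogen, the more nucleophilic of the two nitrogens, and the salt should precipitate.

Step 6
Reactants: 8 racemic sulfone; 11 N-(2-tert-butoxy-2-oxoethyl)quinidinium or -quininium bromide (the pseudoenantiomer required for 13)
Product: 13 tert-butyl (2S,3S)-4-chloro-3-(3,5-dimethoxyphenyl)-6-methoxy-2,3-dihydro-1-benzofuran-2-carboxylate, via o-quinone methide 12 (not isolated)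
Conditions: Cs2CO3, CH2Cl2, 0 °C → rt
Reagents that add atoms: none
Why: Formal (4+1) annulation of an o-quinone methide with a carbonyl-stabilised ammonium ylide: the base expels sulfinate from 8 and deprotonates 11, the ylide adds to the methide carbon (C3–C2 bond) and the phenoxide displaces the amine in a 5-exo-tet closure (O1–C2 bond) that puts the ester trans to the C3 aryl group, while the cinchona ammonium group selects the face and should set C2 and C3 as S,S.

Step 7
Reactants: 13 tert-butyl (2S,3S)-4-chloro-3-(3,5-dimethoxyphenyl)-6-methoxy-2,3-dihydro-1-benzofuran-2-carboxylate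
Product: 14 [(2S,3S)-4-chloro-3-(3,5-dimethoxyphenyl)-6-methoxy-2,3-dihydro-1-benzofuran-2-yl]methanol
Conditions: LiAlH4, THF, 0 °C
Reagents that add atoms: none
Why: Hydride reduction of the ester to the primary alcohol should leave the stereocentres and the aryl chloride untouched.

Step 8
Reactants: 14 [(2S,3S)-4-chloro-3-(3,5-dimethoxyphenyl)-6-methoxy-2,3-dihydro-1-benzofuran-2-yl]methanol
Product: 16 (3E)-4-[(2R,3S)-4-chloro-3-(3,5-dimethoxyphenyl)-6-methoxy-2,3-dihydro-1-benzofuran-2-yl]but-3-en-2-one, via aldehyde 15 (not isolated)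
Conditions: Dess–Martin periodinane, CH2Cl2, 0 °C → rt; then Ph3P=CHC(O)CH3, rt
Reagents that add atoms: 1-(triphenylphosphoranylidene)propan-2-one CC(=O)C=P(c1ccccc1)(c1ccccc1)c1ccccc1
Why: Dess–Martin oxidation followed in the same flask by Wittig olefination with a stabilised ylide should give the E enone without isolation of the epimerisable α-aryloxy aldehyde, C2 becoming R only through a change of substituent priority.

Step 9
Reactants: 16 (3E)-4-[(2R,3S)-4-chloro-3-(3,5-dimethoxyphenyl)-6-methoxy-2,3-dihydro-1-benzofuran-2-yl]but-3-en-2-one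
Product: 18 (3E)-1-diazo-4-[(2R,3S)-4-chloro-3-(3,5-dimethoxyphenyl)-6-methoxy-2,3-dihydro-1-benzofuran-2-yl]but-3-en-2-one, via trifluoroacetyl diketone 17 (not isolated)
Conditions: LiN(SiMe3)2, THF, −78 °C; CF3CO2CH2CF3; dilute HCl wash; then 4-AcNHC6H4SO2N3, Et3N, H2O, MeCN, rt
Reagents that add atoms: 4-acetamidobenzenesulfonyl azide CC(=O)Nc1ccc(cc1)S(=O)(=O)N=[N+]=[N-]
Why: Detrifluoroacetylative diazo transfer: kinetic deprotonation of the methyl group, Claisen trifluoroacetylation and Regitz-type transfer with loss of the trifluoroacetyl group should give the α′-diazo enone under conditions too mild to affect C2 or the E alkene.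

Step 10
Reactants: 19 (3,5-dimethoxyphenyl)acetic acid; 20 (4S)-4-benzyl-1,3-oxazolidin-2-one
Product: 22 (4S)-4-benzyl-3-[(3,5-dimethoxyphenyl)acetyl]-1,3-oxazolidin-2-one, via mixed anhydride 21 (not isolated)
Conditions: t-BuCOCl, Et3N, THF, −20 °C; then 20, LiCl, rt
Reagents that add atoms: none
Why: N-Acylation of the oxazolidinone through the mixed pivalic anhydride with LiCl activation is mild enough to avoid ketene formation from the arylacetyl unit.

Step 11
Reactants: 22 (4S)-4-benzyl-3-[(3,5-dimethoxyphenyl)acetyl]-1,3-oxazolidin-2-one; 23 2,4-dimethoxybenzaldehyde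
Product: 25 (4S)-4-benzyl-3-[(2R,3S)-3-(2,4-dimethoxyphenyl)-2-(3,5-dimethoxyphenyl)-3-hydroxypropanoyl]-1,3-oxazolidin-2-one, via trimethylsilyl ether 24 (not isolated)
Conditions: MgCl2 (20 mol %), Et3N, Me3SiCl, EtOAc, rt; then n-Bu4NF, AcOH, THF, 0 °C
Reagents that add atoms: none
Why: MgCl2-catalysed anti-aldol reaction of an N-acyloxazolidinone with an aromatic aldehyde: soft enolisation gives the chelated Z enolate, which should add to the aldehyde on the face away from the benzyl group through a boat-like transition state, setting C3' (2R in the imide) and C2' anti to it, with silylation of the aldolate making the addition irreversible.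

Step 12
Reactants: 25 anti-aldol adduct
Product: 26 (4S)-4-benzyl-3-[(2R,3S)-3-{[tert-butyl(dimethyl)silyl]oxy}-3-(2,4-dimethoxyphenyl)-2-(3,5-dimethoxyphenyl)propanoyl]-1,3-oxazolidin-2-one
Conditions: t-BuMe2SiOTf, 2,6-lutidine, CH2Cl2, −78 °C
Reagents that add atoms: tert-butyldimethylsilyl trifluoromethanesulfonate CC(C)(C)[Si](C)(C)OS(=O)(=O)C(F)(F)F
Why: Silylation with the silyl triflate and 2,6-lutidine should protect the hindered benzylic hydroxyl, which blocks retro-aldol cleavage and keeps the ionisable C2' oxygen masked until step 17.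

Step 13
Reactants: 26 silylated aldol adduct
Product: 27 (2S,3S)-3-{[tert-butyl(dimethyl)silyl]oxy}-3-(2,4-dimethoxyphenyl)-2-(3,5-dimethoxyphenyl)propan-1-ol
Conditions: LiBH4, MeOH (1 equiv), THF, 0 °C
Reagents that add atoms: none
Why: Reductive removal of the auxiliary by borohydride attack on the exocyclic imide carbonyl should give the primary alcohol without enolising the α-aryl centre C3', and the oxazolidinone is recovered.

Step 14
Reactants: 27 (2S,3S)-3-{[tert-butyl(dimethyl)silyl]oxy}-3-(2,4-dimethoxyphenyl)-2-(3,5-dimethoxyphenyl)propan-1-ol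
Product: 29 tert-butyl{[(1S,2R)-1-(2,4-dimethoxyphenyl)-2-(3,5-dimethoxyphenyl)but-3-yn-1-yl]oxy}dimethylsilane, via aldehyde 28 (not isolated)
Conditions: Dess–Martin periodinane, pyridine, CH2Cl2, 0 °C; then Me3SiC(Li)N2 (from Me3SiCHN2, n-BuLi), THF, −78 → 0 °C
Reagents that add atoms: (trimethylsilyl)diazomethane C[Si](C)(C)C=[N+]=[N-]
Why: Dess–Martin oxidation and Colvin homologation: the lithiated silyldiazomethane should add to the crude aldehyde at −78 °C faster than it enolises it, and Peterson elimination, loss of N2 and a 1,2-hydrogen shift of the alkylidene carbene then give the terminal alkyne with C3' unchanged.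

Step 15
Reactants: 29 terminal alkyne
Product: 32 tert-butyl{[(1S,2S)-1-(2,4-dimethoxyphenyl)-2-(3,5-dimethoxyphenyl)-4-{[tri(propan-2-yl)silyl]oxy}but-3-yn-1-yl]oxy}dimethylsilane, via lithium acetylide 30 (not isolated), via lithium ynolate 31 (not isolated)
Conditions: n-BuLi, THF, −78 °C; t-BuOOLi (from t-BuOOH, LiN(SiMe3)2), −78 → 0 °C; then i-Pr3SiOTf, −78 → 0 °C
Reagents that add atoms: tert-butyl hydroperoxide CC(C)(C)OO; triisopropylsilyl trifluoromethanesulfonate CC(C)[Si](C(C)C)(C(C)C)OS(=O)(=O)C(F)(F)F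
Why: Oxidation of the lithium acetylide by lithium tert-butyl peroxide should give the ynolate, which the bulky silyl triflate traps on oxygen, a known route to triisopropylsiloxyalkynes that involves no acid and no carbonyl group next to C3'.

Step 16
Reactants: 18 (3E)-1-diazo-4-[(2R,3S)-4-chloro-3-(3,5-dimethoxyphenyl)-6-methoxy-2,3-dihydro-1-benzofuran-2-yl]but-3-en-2-one; 32 siloxyalkyne (1.3 equiv)
Product: 37 2-[(1S,2S)-2-{[tert-butyl(dimethyl)silyl]oxy}-2-(2,4-dimethoxyphenyl)-1-(3,5-dimethoxyphenyl)ethyl]-6-[(2S,3S)-4-chloro-3-(3,5-dimethoxyphenyl)-6-methoxy-2,3-dihydro-1-benzofuran-2-yl]-3-{[tri(propan-2-yl)silyl]oxy}phenol, via vinylketene 33 (not isolated), via vinylcyclobutenone 34 (not isolated), via dienylketene 35 (not isolated), via cyclohexadienone 36 (not isolated)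
Conditions: hν (medium-pressure Hg lamp, Pyrex filter), ClCH2CH2Cl, rt; then 80 °C
Reagents that add atoms: none
Why: Light induces Wolff rearrangement of 18 (C6' migrates to C5' as N2 leaves) to vinylketene 33, and the electron-rich alkyne 32 adds in a regioselective (2+2) cycloaddition, its nucleophilic carbon C3a' bonding to the ketene carbonyl carbon C7a' and C4' to C5', to give cyclobutenone 34. Four-electron electrocyclic opening of 34 gives dienylketene 35, six-electron electrocyclisation (C7a'–C7') closes ring C as cyclohexadienone 36, and tautomerisation gives phenol 37, heating serving to complete the opening and closure. The closest known reaction type is the Danheiser benzannulation of α-diazo ketones with siloxyalkynes in its photochemical Wolff variant. Ring C is the only ring closed, by thermal 6π electrocyclisation, and no stereocentre is created. The selectivity needed is regiochemical and follows from the polarity of ketene and ynol ether, which puts the free hydroxyl on C7a' and the silyl ether on C4'. The E alkene of 18 keeps H–C2 away from the ketene carbon (no 1,5-hydrogen shift), the neutral medium should leave C2, C3, C3' and C2' unepimerised, and light above 300 nm spares the aryl chloride.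

Step 17
Reactants: 37 benzannulation product
Product: 38 {[(2S,3S)-7-[(2S,3S)-4-chloro-3-(3,5-dimethoxyphenyl)-6-methoxy-2,3-dihydro-1-benzofuran-2-yl]-2-(2,4-dimethoxyphenyl)-3-(3,5-dimethoxyphenyl)-2,3-dihydro-1-benzofuran-4-yl]oxy}tri(propan-2-yl)silane
Conditions: CF3CO2H, CH2Cl2, 0 °C
Reagents that add atoms: none
Why: Acid should ionise the C2' silyl ether to a cation stabilised by the 2,4-dimethoxyphenyl ring, which the free C7a' hydroxyl captures in a 5-exo cyclisation (SN1 etherification), the C4' oxygen being blocked by its silyl group and the trans relation of the C2' and C3' aryl groups following from the less strained transition state and from reversibility of the ionisation.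

Step 18
Reactants: 38 bis(dihydrobenzofuran) heptamethyl ether
Product: 40 (2S,3S)-7-[(2S,3S)-4-chloro-3-(3,5-dihydroxyphenyl)-6-hydroxy-2,3-dihydro-1-benzofuran-2-yl]-2-(2,4-dihydroxyphenyl)-3-(3,5-dihydroxyphenyl)-2,3-dihydro-1-benzofuran-4-ol, via heptaphenol silyl ether 39 (not isolated)
Conditions: BBr3, CH2Cl2, −78 °C → rt; MeOH, 0 °C; then n-Bu4NF, AcOH, THF, rt
Reagents that add atoms: none
Why: BBr3 cleavage of the seven aryl methyl ethers is placed here, while ring B still carries chlorine in place of the styryl group, so that no alkene is present to trap a benzylic cation, and the C4' silyl ether is removed only afterwards by fluoride so that a dihydrofuran ring opened reversibly by the Lewis acid can only reclose to the same ether.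

Step 19
Reactants: 40 octaphenol
Product: 41 octaacetate of 40
Conditions: Ac2O, pyridine, DMAP (cat.), rt
Reagents that add atoms: acetic anhydride CC(=O)OC(C)=O
Why: Peracetylation should convert the air-sensitive octaphenol into a stable, chromatographable ester that tolerates the coupling conditions.

Step 20
Reactants: 41 octaacetate; 42 4-ethenylphenyl acetate
Product: 43 nonaacetate of the target
Conditions: Pd[P(t-Bu)3]2 (5 mol %), Cy2NMe, 1,4-dioxane, 100 °C
Reagents that add atoms: none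
Why: Mizoroki–Heck coupling of the aryl chloride, made possible by the bulky electron-rich phosphine, should arylate the terminal carbon of the styrene and give the E stilbene by syn β-hydride elimination, the tertiary amine base leaving the aryl acetates intact.

Step 21
Reactants: 43 nonaacetate
Product: 44 (2S,3S)-2-(2,4-dihydroxyphenyl)-3-(3,5-dihydroxyphenyl)-7-{(2S,3S)-3-(3,5-dihydroxyphenyl)-6-hydroxy-4-[(E)-2-(4-hydroxyphenyl)ethenyl]-2,3-dihydro-1-benzofuran-2-yl}-2,3-dihydro-1-benzofuran-4-ol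
Conditions: K2CO3 (cat.), degassed MeOH, 0 °C → rt; then Amberlite IR-120 (H+ form)
Reagents that add atoms: none
Why: Carbonate-catalysed transesterification with methanol (Zemplén-type) should remove all nine acetyl groups under conditions that touch neither the stilbene nor the four stereocentres, giving the target.

Compound list
1 | 1-chloro-3,5-dimethoxybenzene | COc1cc(Cl)cc(OC)c1 | starting material
2 | N-[(2-chloro-4,6-dimethoxyphenyl)methylidene]-N-methylmethanaminium chloride | C[N+](C)=Cc1c(Cl)cc(OC)cc1OC.[Cl-] | intermediate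
3 | 2-chloro-4,6-dimethoxybenzaldehyde | COc1cc(Cl)c(C=O)c(OC)c1 | intermediate
4 | 2-chloro-6-hydroxy-4-methoxybenzaldehyde | COc1cc(O)c(C=O)c(Cl)c1 | intermediate
5 | 1-bromo-3,5-dimethoxybenzene | COc1cc(Br)cc(OC)c1 | starting material
6 | 3,5-dimethoxyphenylmagnesium bromide | COc1cc(cc(OC)c1)[Mg]Br | intermediate
7 | racemic 3-chloro-2-[(3,5-dimethoxyphenyl)(hydroxy)methyl]-5-methoxyphenol | COc1cc(O)c(C(O)c2cc(OC)cc(OC)c2)c(Cl)c1 | intermediate
8 | racemic 3-chloro-2-[(3,5-dimethoxyphenyl)(4-methylbenzenesulfonyl)methyl]-5-methoxyphenol | COc1cc(O)c(C(c2cc(OC)cc(OC)c2)S(=O)(=O)c2ccc(C)cc2)c(Cl)c1 | intermediate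
9 | quinidine or quinine (the SMILES of 9 and 11 omit the stereocentres of the alkaloid) | COC1=CC2=C(C=CN=C2C=C1)C(C3CC4CCN3CC4C=C)O | starting material
10 | tert-butyl bromoacetate | CC(C)(C)OC(=O)CBr | starting material
11 | N-(2-tert-butoxy-2-oxoethyl)quinidinium or -quininium bromide | COC1=CC2=C(C=CN=C2C=C1)C(C3CC4CC[N+]3(CC(=O)OC(C)(C)C)CC4C=C)O.[Br-] | intermediate
12 | 3-chloro-2-[(3,5-dimethoxyphenyl)methylidene]-5-methoxycyclohexa-3,5-dien-1-one | COC1=CC(=O)C(=Cc2cc(OC)cc(OC)c2)C(Cl)=C1 | intermediate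
13 | tert-butyl (2S,3S)-4-chloro-3-(3,5-dimethoxyphenyl)-6-methoxy-2,3-dihydro-1-benzofuran-2-carboxylate | Clc1cc(OC)cc2c1[C@H](c1cc(OC)cc(OC)c1)[C@@H](C(=O)OC(C)(C)C)O2 | intermediate
14 | [(2S,3S)-4-chloro-3-(3,5-dimethoxyphenyl)-6-methoxy-2,3-dihydro-1-benzofuran-2-yl]methanol | Clc1cc(OC)cc2c1[C@H](c1cc(OC)cc(OC)c1)[C@@H](CO)O2 | intermediate
15 | (2S,3S)-4-chloro-3-(3,5-dimethoxyphenyl)-6-methoxy-2,3-dihydro-1-benzofuran-2-carbaldehyde | Clc1cc(OC)cc2c1[C@H](c1cc(OC)cc(OC)c1)[C@@H](C=O)O2 | intermediate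
16 | (3E)-4-[(2R,3S)-4-chloro-3-(3,5-dimethoxyphenyl)-6-methoxy-2,3-dihydro-1-benzofuran-2-yl]but-3-en-2-one | Clc1cc(OC)cc2c1[C@H](c1cc(OC)cc(OC)c1)[C@@H](/C=C/C(C)=O)O2 | intermediate
17 | (5E)-6-[(2R,3S)-4-chloro-3-(3,5-dimethoxyphenyl)-6-methoxy-2,3-dihydro-1-benzofuran-2-yl]-1,1,1-trifluorohex-5-ene-2,4-dione | Clc1cc(OC)cc2c1[C@H](c1cc(OC)cc(OC)c1)[C@@H](/C=C/C(=O)CC(=O)C(F)(F)F)O2 | intermediate
18 | (3E)-1-diazo-4-[(2R,3S)-4-chloro-3-(3,5-dimethoxyphenyl)-6-methoxy-2,3-dihydro-1-benzofuran-2-yl]but-3-en-2-one | Clc1cc(OC)cc2c1[C@H](c1cc(OC)cc(OC)c1)[C@@H](/C=C/C(=O)C=[N+]=[N-])O2 | intermediate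
19 | (3,5-dimethoxyphenyl)acetic acid | COc1cc(CC(=O)O)cc(OC)c1 | starting material
20 | (4S)-4-benzyl-1,3-oxazolidin-2-one | O=C1N[C@@H](Cc2ccccc2)CO1 | starting material
21 | (3,5-dimethoxyphenyl)acetic 2,2-dimethylpropanoic anhydride | COc1cc(CC(=O)OC(=O)C(C)(C)C)cc(OC)c1 | intermediate
22 | (4S)-4-benzyl-3-[(3,5-dimethoxyphenyl)acetyl]-1,3-oxazolidin-2-one | O=C1OC[C@H](Cc2ccccc2)N1C(=O)Cc1cc(OC)cc(OC)c1 | intermediate
23 | 2,4-dimethoxybenzaldehyde | COc1ccc(C=O)c(OC)c1 | starting material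
24 | (4S)-4-benzyl-3-[(2R,3S)-3-(2,4-dimethoxyphenyl)-2-(3,5-dimethoxyphenyl)-3-(trimethylsilyloxy)propanoyl]-1,3-oxazolidin-2-one | O=C1OC[C@H](Cc2ccccc2)N1C(=O)[C@H](c1cc(OC)cc(OC)c1)[C@@H](c1ccc(OC)cc1OC)O[Si](C)(C)C | intermediate
25 | (4S)-4-benzyl-3-[(2R,3S)-3-(2,4-dimethoxyphenyl)-2-(3,5-dimethoxyphenyl)-3-hydroxypropanoyl]-1,3-oxazolidin-2-one | O=C1OC[C@H](Cc2ccccc2)N1C(=O)[C@H](c1cc(OC)cc(OC)c1)[C@@H](c1ccc(OC)cc1OC)O | intermediate
26 | (4S)-4-benzyl-3-[(2R,3S)-3-{[tert-butyl(dimethyl)silyl]oxy}-3-(2,4-dimethoxyphenyl)-2-(3,5-dimethoxyphenyl)propanoyl]-1,3-oxazolidin-2-one | O=C1OC[C@H](Cc2ccccc2)N1C(=O)[C@H](c1cc(OC)cc(OC)c1)[C@@H](c1ccc(OC)cc1OC)O[Si](C)(C)C(C)(C)C | intermediate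
27 | (2S,3S)-3-{[tert-butyl(dimethyl)silyl]oxy}-3-(2,4-dimethoxyphenyl)-2-(3,5-dimethoxyphenyl)propan-1-ol | OC[C@H](c1cc(OC)cc(OC)c1)[C@@H](c1ccc(OC)cc1OC)O[Si](C)(C)C(C)(C)C | intermediate
28 | (2R,3S)-3-{[tert-butyl(dimethyl)silyl]oxy}-3-(2,4-dimethoxyphenyl)-2-(3,5-dimethoxyphenyl)propanal | O=C[C@H](c1cc(OC)cc(OC)c1)[C@@H](c1ccc(OC)cc1OC)O[Si](C)(C)C(C)(C)C | intermediate
29 | tert-butyl{[(1S,2R)-1-(2,4-dimethoxyphenyl)-2-(3,5-dimethoxyphenyl)but-3-yn-1-yl]oxy}dimethylsilane | C#C[C@H](c1cc(OC)cc(OC)c1)[C@@H](c1ccc(OC)cc1OC)O[Si](C)(C)C(C)(C)C | intermediate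
30 | lithium acetylide of 29 | [Li]C#C[C@H](c1cc(OC)cc(OC)c1)[C@@H](c1ccc(OC)cc1OC)O[Si](C)(C)C(C)(C)C | intermediate
31 | lithium (3S,4S)-4-{[tert-butyl(dimethyl)silyl]oxy}-4-(2,4-dimethoxyphenyl)-3-(3,5-dimethoxyphenyl)but-1-yn-1-olate | [Li]OC#C[C@H](c1cc(OC)cc(OC)c1)[C@@H](c1ccc(OC)cc1OC)O[Si](C)(C)C(C)(C)C | intermediate
32 | tert-butyl{[(1S,2S)-1-(2,4-dimethoxyphenyl)-2-(3,5-dimethoxyphenyl)-4-{[tri(propan-2-yl)silyl]oxy}but-3-yn-1-yl]oxy}dimethylsilane | CC(C)[Si](C(C)C)(C(C)C)OC#C[C@H](c1cc(OC)cc(OC)c1)[C@@H](c1ccc(OC)cc1OC)O[Si](C)(C)C(C)(C)C | intermediate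
33 | (3E)-4-[(2R,3S)-4-chloro-3-(3,5-dimethoxyphenyl)-6-methoxy-2,3-dihydro-1-benzofuran-2-yl]buta-1,3-dien-1-one | Clc1cc(OC)cc2c1[C@H](c1cc(OC)cc(OC)c1)[C@@H](/C=C/C=C=O)O2 | intermediate
34 | 4-{(E)-2-[(2R,3S)-4-chloro-3-(3,5-dimethoxyphenyl)-6-methoxy-2,3-dihydro-1-benzofuran-2-yl]ethenyl}-2-[(1S,2S)-2-{[tert-butyl(dimethyl)silyl]oxy}-2-(2,4-dimethoxyphenyl)-1-(3,5-dimethoxyphenyl)ethyl]-3-{[tri(propan-2-yl)silyl]oxy}cyclobut-2-en-1-one (C4 of the four-membered ring unassigned) | O=C1C(/C=C/[C@H]2Oc3cc(OC)cc(Cl)c3[C@@H]2c2cc(OC)cc(OC)c2)C(O[Si](C(C)C)(C(C)C)C(C)C)=C1[C@H](c1cc(OC)cc(OC)c1)[C@@H](c1ccc(OC)cc1OC)O[Si](C)(C)C(C)(C)C | intermediate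
35 | 2-[(1S,2S)-2-{[tert-butyl(dimethyl)silyl]oxy}-2-(2,4-dimethoxyphenyl)-1-(3,5-dimethoxyphenyl)ethyl]-6-[(2R,3S)-4-chloro-3-(3,5-dimethoxyphenyl)-6-methoxy-2,3-dihydro-1-benzofuran-2-yl]-3-{[tri(propan-2-yl)silyl]oxy}hexa-1,3,5-trien-1-one (C2 and C5 cis across C3=C4, C5=C6 E) | O=C=C([C@H](c1cc(OC)cc(OC)c1)[C@@H](c1ccc(OC)cc1OC)O[Si](C)(C)C(C)(C)C)/C(O[Si](C(C)C)(C(C)C)C(C)C)=C\C=C\[C@H]1Oc2cc(OC)cc(Cl)c2[C@@H]1c1cc(OC)cc(OC)c1 | intermediate
36 | 2-[(1S,2S)-2-{[tert-butyl(dimethyl)silyl]oxy}-2-(2,4-dimethoxyphenyl)-1-(3,5-dimethoxyphenyl)ethyl]-6-[(2S,3S)-4-chloro-3-(3,5-dimethoxyphenyl)-6-methoxy-2,3-dihydro-1-benzofuran-2-yl]-3-{[tri(propan-2-yl)silyl]oxy}cyclohexa-2,4-dien-1-one (C6 of the six-membered ring unassigned) | O=C1C([C@H](c2cc(OC)cc(OC)c2)[C@@H](c2ccc(OC)cc2OC)O[Si](C)(C)C(C)(C)C)=C(O[Si](C(C)C)(C(C)C)C(C)C)C=CC1[C@H]1Oc2cc(OC)cc(Cl)c2[C@@H]1c1cc(OC)cc(OC)c1 | intermediate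
37 | 2-[(1S,2S)-2-{[tert-butyl(dimethyl)silyl]oxy}-2-(2,4-dimethoxyphenyl)-1-(3,5-dimethoxyphenyl)ethyl]-6-[(2S,3S)-4-chloro-3-(3,5-dimethoxyphenyl)-6-methoxy-2,3-dihydro-1-benzofuran-2-yl]-3-{[tri(propan-2-yl)silyl]oxy}phenol | Clc1cc(OC)cc2c1[C@H](c1cc(OC)cc(OC)c1)[C@@H](c1ccc(O[Si](C(C)C)(C(C)C)C(C)C)c(c1O)[C@H](c1cc(OC)cc(OC)c1)[C@@H](c1ccc(OC)cc1OC)O[Si](C)(C)C(C)(C)C)O2 | intermediate
38 | {[(2S,3S)-7-[(2S,3S)-4-chloro-3-(3,5-dimethoxyphenyl)-6-methoxy-2,3-dihydro-1-benzofuran-2-yl]-2-(2,4-dimethoxyphenyl)-3-(3,5-dimethoxyphenyl)-2,3-dihydro-1-benzofuran-4-yl]oxy}tri(propan-2-yl)silane | Clc1cc(OC)cc2c1[C@H](c1cc(OC)cc(OC)c1)[C@@H](c1ccc(O[Si](C(C)C)(C(C)C)C(C)C)c3c1O[C@H](c1ccc(OC)cc1OC)[C@H]3c1cc(OC)cc(OC)c1)O2 | intermediate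
39 | heptaphenol corresponding to 38 with the C4' triisopropylsilyl ether retained | Clc1cc(O)cc2c1[C@H](c1cc(O)cc(O)c1)[C@@H](c1ccc(O[Si](C(C)C)(C(C)C)C(C)C)c3c1O[C@H](c1ccc(O)cc1O)[C@H]3c1cc(O)cc(O)c1)O2 | intermediate
40 | (2S,3S)-7-[(2S,3S)-4-chloro-3-(3,5-dihydroxyphenyl)-6-hydroxy-2,3-dihydro-1-benzofuran-2-yl]-2-(2,4-dihydroxyphenyl)-3-(3,5-dihydroxyphenyl)-2,3-dihydro-1-benzofuran-4-ol | Clc1cc(O)cc2c1[C@H](c1cc(O)cc(O)c1)[C@@H](c1ccc(O)c3c1O[C@H](c1ccc(O)cc1O)[C@H]3c1cc(O)cc(O)c1)O2 | intermediate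
41 | octaacetate of 40 | Clc1cc(OC(C)=O)cc2c1[C@H](c1cc(OC(C)=O)cc(OC(C)=O)c1)[C@@H](c1ccc(OC(C)=O)c3c1O[C@H](c1ccc(OC(C)=O)cc1OC(C)=O)[C@H]3c1cc(OC(C)=O)cc(OC(C)=O)c1)O2 | intermediate
42 | 4-ethenylphenyl acetate | CC(=O)Oc1ccc(C=C)cc1 | starting material
43 | nonaacetate of 44 | CC(=O)Oc1ccc(/C=C/c2cc(OC(C)=O)cc3c2[C@H](c2cc(OC(C)=O)cc(OC(C)=O)c2)[C@@H](c2ccc(OC(C)=O)c4c2O[C@H](c2ccc(OC(C)=O)cc2OC(C)=O)[C@H]4c2cc(OC(C)=O)cc(OC(C)=O)c2)O3)cc1 | intermediate
44 | (2S,3S)-2-(2,4-dihydroxyphenyl)-3-(3,5-dihydroxyphenyl)-7-{(2S,3S)-3-(3,5-dihydroxyphenyl)-6-hydroxy-4-[(E)-2-(4-hydroxyphenyl)ethenyl]-2,3-dihydro-1-benzofuran-2-yl}-2,3-dihydro-1-benzofuran-4-ol | Oc1ccc(/C=C/c2cc(O)cc3c2[C@H](c2cc(O)cc(O)c2)[C@@H](c2ccc(O)c4c2O[C@H](c2ccc(O)cc2O)[C@H]4c2cc(O)cc(O)c2)O3)cc1 | target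

Total step count: 21 (including step 5, the preparation of salt 11).
Longest linear sequence: 14 steps (1 → 44 through steps 1–4, 6–9 and 16–21); the siloxyalkyne branch (steps 10–15) joins at step 16.

Steps most likely to fail

1. Step 16 (key step). The vinylketene may dimerise, or acylate the product phenol, faster than the α-branched siloxyalkyne captures it, and long irradiation may degrade the electron-rich arenes.

2. Step 6. Facial discrimination or trans selectivity may be poor because the chlorine next to the methide carbon twists the o-quinone methide and slows ring closure relative to reversal of the ylide addition. Fallback: sulfone 8 is treated with the achiral salt (2-tert-butoxy-2-oxoethyl)trimethylammonium bromide and Cs2CO3 to give racemic trans-tert-butyl 4-chloro-3-(3,5-dimethoxyphenyl)-6-methoxy-2,3-dihydro-1-benzofuran-2-carboxylate F1. This is resolved by preparative supercritical-fluid chromatography on a polysaccharide chiral phase; the (2S,3S) enantiomer is 13, where the route resumes.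

3. Step 14. The basic silyldiazomethane anion may enolise the α-aryl aldehyde, causing epimerisation at C3' or β-elimination of the silyloxy group. Fallback: aldehyde 28, made from alcohol 27 as before, is converted under non-basic Ramirez conditions (CBr4, PPh3, Zn, pyridine buffer, CH2Cl2, 0 °C) into tert-butyl{[(1S,2R)-4,4-dibromo-1-(2,4-dimethoxyphenyl)-2-(3,5-dimethoxyphenyl)but-3-en-1-yl]oxy}dimethylsilane F2 (Corey–Fuchs sequence). n-BuLi (2.1 equiv, THF, −78 °C) then gives lithium acetylide 30 directly by bromine–lithium exchange and 1,2-hydrogen shift, and step 15 continues from 30 with the peroxide and the silyl triflate.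

Further compounds
F1 | step 6 | racemic trans-tert-butyl 4-chloro-3-(3,5-dimethoxyphenyl)-6-methoxy-2,3-dihydro-1-benzofuran-2-carboxylate (13 and its enantiomer) | Clc1cc(OC)cc2c1[C@H](c1cc(OC)cc(OC)c1)[C@@H](C(=O)OC(C)(C)C)O2.Clc1cc(OC)cc2c1[C@@H](c1cc(OC)cc(OC)c1)[C@H](C(=O)OC(C)(C)C)O2
F2 | step 14 | tert-butyl{[(1S,2R)-4,4-dibromo-1-(2,4-dimethoxyphenyl)-2-(3,5-dimethoxyphenyl)but-3-en-1-yl]oxy}dimethylsilane | BrC(Br)=C[C@H](c1cc(OC)cc(OC)c1)[C@@H](c1ccc(OC)cc1OC)O[Si](C)(C)C(C)(C)C
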